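**Retrosynthetic overview**

- The strategy rests on the chain C8–C3'=C4'–C5'(Me)2–O. In the target it is closed as a butenolide through the carboxyl oxygen O1'. Closed instead through O7 of ring A, the same chain is an angular 2,2-dimethyl-2H-pyran fused across C7–C8.
- Target 15 ← O-methylation of phenol 13 ← oxygen swap of pyranoflavone acid 11 (break O7–C5', make O1'–C5').
- Acid 11 ← ester 10 ← propargyl Claisen / 1,5-H shift / oxa-6π cascade of alkynoate ether 6, which forms C8–C3'.
- Ether 6 ← 7-hydroxyflavone 1 + 3-chloro-3-methylbut-1-yne 2, then CO/MeOH on the alkyne terminus.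
- Ring order: flavone rings (purchased) → pyran ring (step 3) → butenolide at the expense of the pyran (step 5).

Key step: step 5

Remark: the target has no stereocentre. Locants C2–C8a are those of the flavone; O1', C2'(=O), C3', C4', C5' are the butenolide atoms, with C3' bonded to C8.

**Step 1**
Reactants: 1 7-hydroxyflavone; 2 3-chloro-3-methylbut-1-yne
Product: 3 7-[(2-methylbut-3-yn-2-yl)oxy]flavone
Conditions: K2CO3, KI (cat.), CuI (cat.), DMF, 65 °C, sealed vessel
Reagents that add atoms: 3-chloro-3-methylbut-1-yne (2), CC(C)(Cl)C#C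
Why: Copper-assisted Williamson-type O-alkylation of an acidic phenol with a tertiary propargylic chloride, the standard entry to aryl 1,1-dimethylpropargyl ethers, should occur at the only hydroxyl group.

**Step 2**
Reactants: 3 7-[(2-methylbut-3-yn-2-yl)oxy]flavone; 4 carbon monoxide; 5 methanol
Product: 6 methyl 4-methyl-4-[(4-oxo-2-phenyl-4H-chromen-7-yl)oxy]pent-2-ynoate
Conditions: PdCl2 (cat.), CuCl2 (2 equiv), NaOAc (2 equiv), CO (1 atm), MeOH/THF, rt
Reagents that add atoms: carbon monoxide (4), [C-]#[O+]; methanol (5), CO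
Why: Palladium-catalysed oxidative alkoxycarbonylation of a terminal alkyne should give the alkynoate under near-neutral conditions that leave the base-sensitive flavone and the tertiary aryl ether untouched.

**Step 3**
Reactants: 6 methyl 4-methyl-4-[(4-oxo-2-phenyl-4H-chromen-7-yl)oxy]pent-2-ynoate
Product: 10 methyl 8,8-dimethyl-4-oxo-2-phenyl-4H,8H-pyrano[2,3-h]chromene-10-carboxylate, via allenyl dienone 7 (not isolated), via allenyl phenol 8 (not isolated), via quinone methide ester 9 (not isolated)
Conditions: 1,2-dichlorobenzene, 180 °C, Ar, no base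
Reagents that add atoms: none
Why: The aryl propargyl ether Claisen rearrangement should deliver the ester-bearing alkyne carbon to C8 (the ortho position favoured in 7-oxygenated chromones), and tautomerisation, 1,5-hydrogen shift and oxa-6π closure should then give the 2,2-dimethyl-2H-pyran with the ester on C10; a base-free, non-polar medium disfavours phenol addition to the allenoate.

**Step 4**
Reactants: 10 methyl 8,8-dimethyl-4-oxo-2-phenyl-4H,8H-pyrano[2,3-h]chromene-10-carboxylate
Product: 11 8,8-dimethyl-4-oxo-2-phenyl-4H,8H-pyrano[2,3-h]chromene-10-carboxylic acid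
Conditions: LiOH·H2O, THF/H2O, rt; then 1 M HCl; light excluded
Reagents that add atoms: lithium hydroxide, [Li+].[OH-]
Why: Saponification of the methyl ester at room temperature should be faster than hydroxide attack on the 2-phenylpyranone, and the pyran ether is inert to base.

**Step 5**
Reactants: 11 8,8-dimethyl-4-oxo-2-phenyl-4H,8H-pyrano[2,3-h]chromene-10-carboxylic acid
Product: 13 8-(5,5-dimethyl-2-oxo-2,5-dihydrofuran-3-yl)-7-hydroxyflavone, via quinone methide acid 12 (not isolated)
Conditions: hν (365 nm LED), MeCN/HFIP (9:1), 5 mM, Ar, rt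
Reagents that add atoms: none
Why: Proposed new method: excitation of the 2H-pyran chromophore of 11 should trigger the retro-oxa-6π ring opening known from photochromic 2H-chromenes, cleaving O7–C5' to give quinone methide 12, in which C3'–C4' is a single bond; rotation about it to the s-trans conformer puts C5' beside the carboxyl group and out of reach of O7. Hydrogen bonding or proton transfer from HFIP to the quinone methide oxygen makes C5' a tertiary, allyl-cation-like terminus, and the carboxyl oxygen adds to it to form O1'–C5', which rearomatises ring A and releases the C7 hydroxyl. The closest known reaction types are the photochemical opening of 2,2-dimethyl-2H-chromenes with 1,6-capture of the quinone methide by alcohols, and the acid lactonization of γ,γ-dimethyl allenoic or β,γ-unsaturated acids. The butenolide closes in a 5-endo mode, tolerable here because the attacked carbon is cation-like and not a plain alkene carbon; no stereocentre is formed. The selectivity needed is carboxyl oxygen over O7 for C5': a quinone methide that recloses at O7 only returns 11, which absorbs again, whereas 13 has lost the pyran chromophore and carries a weakly nucleophilic, acidic flavone phenol, so the mixture should drain to the lactone even if the two isomers lie close in energy.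

**Step 6**
Reactants: 13 8-(5,5-dimethyl-2-oxo-2,5-dihydrofuran-3-yl)-7-hydroxyflavone; 14 iodomethane
Product: 15 8-(5,5-dimethyl-2-oxo-2,5-dihydrofuran-3-yl)-7-methoxyflavone (target)
Conditions: MeI, K2CO3, DMF, rt
Reagents that add atoms: iodomethane (14), CI
Why: Williamson methylation of the acidic C7 phenol should be fast at room temperature, which keeps the phenolate from expelling the lactone carboxylate and returning to the pyran carboxylate; the lactone has no other alkylatable site.

**Compound list**

1 | 7-hydroxyflavone (7-hydroxy-2-phenyl-4H-chromen-4-one) | Oc1ccc2c(=O)cc(-c3ccccc3)oc2c1 | starting material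
2 | 3-chloro-3-methylbut-1-yne | CC(C)(Cl)C#C | starting material
3 | 7-[(2-methylbut-3-yn-2-yl)oxy]flavone | C#CC(C)(C)Oc1ccc2c(=O)cc(-c3ccccc3)oc2c1 | intermediate
4 | carbon monoxide | [C-]#[O+] | starting material
5 | methanol | CO | starting material
6 | methyl 4-methyl-4-[(4-oxo-2-phenyl-4H-chromen-7-yl)oxy]pent-2-ynoate | COC(=O)C#CC(C)(C)Oc1ccc2c(=O)cc(-c3ccccc3)oc2c1 | intermediate
7 | methyl 2-(4,7-dioxo-2-phenyl-7,8-dihydro-4H-chromen-8-yl)-4-methylpenta-2,3-dienoate (allenyl dienone, racemic at C8) | COC(=O)C(=C=C(C)C)C1C(=O)C=CC2=C1OC(=CC2=O)c1ccccc1 | intermediate (not isolated)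
8 | methyl 2-(7-hydroxy-4-oxo-2-phenyl-4H-chromen-8-yl)-4-methylpenta-2,3-dienoate (allenyl phenol) | COC(=O)C(=C=C(C)C)c1c(O)ccc2c(=O)cc(-c3ccccc3)oc12 | intermediate (not isolated)
9 | methyl 2-(4,7-dioxo-2-phenyl-4H-chromen-8(7H)-ylidene)-4-methylpent-3-enoate (quinone methide ester, diene arm cis to C7=O) | COC(=O)/C(C=C(C)C)=C1/C(=O)C=CC2=C1OC(=CC2=O)c1ccccc1 | intermediate (not isolated)
10 | methyl 8,8-dimethyl-4-oxo-2-phenyl-4H,8H-pyrano[2,3-h]chromene-10-carboxylate | COC(=O)C1=CC(C)(C)Oc2ccc3c(=O)cc(-c4ccccc4)oc3c21 | intermediate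
11 | 8,8-dimethyl-4-oxo-2-phenyl-4H,8H-pyrano[2,3-h]chromene-10-carboxylic acid | O=C(O)C1=CC(C)(C)Oc2ccc3c(=O)cc(-c4ccccc4)oc3c21 | intermediate
12 | 2-(4,7-dioxo-2-phenyl-4H-chromen-8(7H)-ylidene)-4-methylpent-3-enoic acid (quinone methide acid) | OC(=O)/C(C=C(C)C)=C1/C(=O)C=CC2=C1OC(=CC2=O)c1ccccc1 | intermediate (not isolated)
13 | 8-(5,5-dimethyl-2-oxo-2,5-dihydrofuran-3-yl)-7-hydroxyflavone | Oc1ccc2c(=O)cc(-c3ccccc3)oc2c1C1=CC(C)(C)OC1=O | intermediate
14 | iodomethane | CI | starting material
15 | 8-(5,5-dimethyl-2-oxo-2,5-dihydrofuran-3-yl)-7-methoxyflavone | COc1ccc2c(=O)cc(-c3ccccc3)oc2c1C1=CC(C)(C)OC1=O | target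

**Total step count:** 6
**Longest linear sequence:** 6 steps (1 → 3 → 6 → 10 → 11 → 13 → 15)

**Steps most likely to fail**

1. Step 5 (proposed new method). The quinone methide may reclose at O7 faster than the carboxyl group captures C5'. A 1,7-hydrogen shift from a C5' methyl to O7 may divert material to a dienyl phenol, or the flavone chromophore may dissipate the excitation without ring opening. Fallback by known chemistry, setting out from 1 and rejoining at 15: 1 would be iodinated at C8 (NIS, DMF, rt) to 7-hydroxy-8-iodoflavone F1. F1 would be methylated (MeI, K2CO3, acetone) to 8-iodo-7-methoxyflavone F2. Sonogashira coupling of F2 with 2-methylbut-3-yn-2-ol (PdCl2(PPh3)2, CuI, Et3N, DMF, 60 °C) should give 8-(3-hydroxy-3-methylbut-1-yn-1-yl)-7-methoxyflavone F3. Palladium-catalysed cyclocarbonylation of this tertiary alkynol (Pd2(dba)3, dppb, CO/H2, CH2Cl2, 95 °C) is expected to deliver the 3-aryl-5,5-dimethylbutenolide, which is 15.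

2. Step 3. The sigmatropic shift may leak to C6 and give the linear pyran, or the phenol of 8 may add to the allenoate before the 1,5-hydrogen shift and close a benzofuran instead. Fallback without a sigmatropic step, setting out from 1 and rejoining at 10: 1 would be acetylated (Ac2O, pyridine) to 7-acetoxyflavone F4. Fries rearrangement (AlCl3, 165 °C) should give 8-acetyl-7-hydroxyflavone F5. Kabbe condensation with acetone (pyrrolidine, toluene, reflux) should give 8,8-dimethyl-2-phenyl-8,9-dihydro-4H,10H-pyrano[2,3-h]chromene-4,10-dione F6. Enolisation and triflation (KHMDS, PhNTf2, THF, −78 °C) should give 8,8-dimethyl-4-oxo-2-phenyl-4H,8H-pyrano[2,3-h]chromen-10-yl trifluoromethanesulfonate F7. Methoxycarbonylation of F7 (Pd(OAc)2, dppp, CO, MeOH, Et3N, DMF, 65 °C) should give 10.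

3. Step 2. Oxidative homocoupling of the terminal alkyne or double carbonylation across the triple bond may compete with monocarbonylation. Fallback setting out from 3 and rejoining at 6: carboxylation of the alkyne C–H with CO2 (AgI cat., Cs2CO3, CO2, DMF, 50 °C) should give 4-methyl-4-[(4-oxo-2-phenyl-4H-chromen-7-yl)oxy]pent-2-ynoic acid F8 as its caesium salt. Alkylation of this salt in the same flask with MeI should give 6.

**Further compounds**

F1 | step 5 | 7-hydroxy-8-iodoflavone | Oc1ccc2c(=O)cc(-c3ccccc3)oc2c1I
F2 | step 5 | 8-iodo-7-methoxyflavone | COc1ccc2c(=O)cc(-c3ccccc3)oc2c1I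
F3 | step 5 | 8-(3-hydroxy-3-methylbut-1-yn-1-yl)-7-methoxyflavone | COc1ccc2c(=O)cc(-c3ccccc3)oc2c1C#CC(C)(C)O
F4 | step 3 | 7-acetoxyflavone | CC(=O)Oc1ccc2c(=O)cc(-c3ccccc3)oc2c1
F5 | step 3 | 8-acetyl-7-hydroxyflavone | CC(=O)c1c(O)ccc2c(=O)cc(-c3ccccc3)oc12
F6 | step 3 | 8,8-dimethyl-2-phenyl-8,9-dihydro-4H,10H-pyrano[2,3-h]chromene-4,10-dione | O=C1CC(C)(C)Oc2ccc3c(=O)cc(-c4ccccc4)oc3c21
F7 | step 3 | 8,8-dimethyl-4-oxo-2-phenyl-4H,8H-pyrano[2,3-h]chromen-10-yl trifluoromethanesulfonate | O=S(=O)(OC1=CC(C)(C)Oc2ccc3c(=O)cc(-c4ccccc4)oc3c21)C(F)(F)F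
F8 | step 2 | 4-methyl-4-[(4-oxo-2-phenyl-4H-chromen-7-yl)oxy]pent-2-ynoic acid | OC(=O)C#CC(C)(C)Oc1ccc2c(=O)cc(-c3ccccc3)oc2c1
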